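I had no constants for this flask, only readings, so I read what time constant they allowed.

| flask | starting material | protic impurity | temperature | remark | time |
|---|---|---|---|---|---|
| east | 3 M | 1.5 M | 25 °C | the very flask that is asked about, followed so far |  |
| north | 3 M | 1 M | 20 °C | run made earlier |  |
| flask | 3.0 M | 1.50 M | 25 °C |  | 8.0 d |

| run | time / d | ring / % |
|---|---|---|
| east | 0.500 | 15.5 |
| east | 0.833 | 18.0 |
| east | 1.25 | 19.3 |
| east | 2.50 | 16.5 |
| east | 4.00 | 13.1 |
| east | 6.00 | 11.1 |
| north | 1.25 | 16.4 |
| north | 3.00 | 17.6 |
| north | 6.00 | 14.5 |
| north | 10.0 | 10.1 |
| north | 12.0 | 8.9 |
| north | 20.0 | 6.4 |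

(each reading ± 0.3 percentage points)

- spring: at 8.0 d take out 90% of the ring then present, then wait 2.5 d
- dawn: at 8.0 d raise the temperature by 15 K, then wait 2.5 d
- autumn: change nothing and wait 2.5 d more

- what is taken out of ring is counted as made
- the analysis behind the earlier runs scatters by 0.3 percentage points, standard deviation

- ring, in percent of the starting material first charged, at 8.0 d
- which option adds most ring ("none" when 2 percentage points or less is all one gets) (spring / dawn / autumn / none)
- ring present, with what was taken out counted in, in percent of the starting material first charged, after spring
- ring present, with what was taken out counted in, in percent of the starting material first charged, after dawn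

I built the flask up in steps. With the main step only, starting material became ring, and ring climbed towards 100% and stayed. But east's highest reading was 19.3%, at 1.25 d, so I added a loss of ring. Ring then fell in proportion to itself, and continuing from east's last reading gave 9.41% at 8.0 d, still falling.

That did not fit either. East lost 3.4 percentage points in 1.50 d, then 2 points in 2.00 d. The rate of fall shrank by a larger factor than the ring did, so I added a floor. The drift of those two rates gave 2.14 d: the relaxation time, in which the distance to the floor shrinks by a factor e. The floor came out at 9.96%, and my ring at 8.0 d at 10.5%.

North was cooler and held less protic impurity. The same reckoning gave 6.42 d and a floor of 5.87%. East was quicker and had the higher floor. Two settings differed between the runs, and I guessed that temperature carried the difference. Dawn is 3.00 such steps, which gave a relaxation time of 0.0789 d, short against 2.5 d. I took the floor after one such step, 16.9%, as a cautious figure for dawn, and chose dawn.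

The forecast differed: 10% now, spring best, 14% after spring and 11% after dawn. It held that “Heating probably shifts the balance mildly towards ring”.

The flask gave 10.2%. Spring added 4.2 points, reaching 14.4%; dawn added 12 points, reaching 22.2%; autumn added −0.39 points. The best was dawn, and the forecast's dawn figure stood 11 points low.

    starting material → ring (k = 0.0270 /h, Ea = 108 kJ/mol)
    2 starting material → open dimer (k = 0.0130 /M/h, Ea = 71.0 kJ/mol)
    ring ⇌ isomer of the product (K = 2.20, k = 0.0150 /h, Ea = 92.0 kJ/mol, ΔH = −90.0 kJ/mol)
    starting material + protic impurity → quenched substrate (k = 0.0330 /M/h, Ea = 88.0 kJ/mol)
    (constants at 25 °C)

In this flask, ring's half-life by the forward passing into isomer of the product was 1.9 d at 0.252 d, short against 8.0 d. At 8.00 d, ring was made at 0.0167 of the rate at which it was used up, each step taken net, and 8.0 d held 3.74 of my relaxation times, with ring at 10.2% and isomer of the product at 20.7%.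

For the neighbour repeat at 0 °C, carrying my relaxation time to that temperature by the east-north ratio, on the same guess, gave a rough 523 d, far beyond 8.0 d, so I expected the isomer of the product to lag. That neighbour gave 0.307% of it against 5.34% of ring.

The data are calculated on assumed constants; scatter was added.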